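**Plan**

1. Cuts, in order: the two ester C–O bonds; C11′=C12′ and C11=C12 (Wittig), giving an ε C15 aldehyde, the C10 trienedial and a β C15 phosphonium salt; in the β ring C3–C4 (retro carbonyl-ene) and then C1–C6 (retro oxy-Cope), which unravels the ring to an open-chain (R)-3-hydroxypseudoionone ketal; this falls to prenal, an allenylboronate and a vinyl ketal (C3–C4, C6–C7).
2. Forward: linear C13 carbinol → anionic oxy-Cope (C1–C6 made, C3–C4 broken) → carbonyl-ene closure of the β ring (C3–C4 remade) → C15 salt → C25 aldehyde → C25 salt → union with the ε C15 aldehyde → double acylation. The β ring is the only ring closed in the route; the ε ring is bought intact in (R)-α-ionone.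
3. Enabling feature: the β ring is a homoallylic alcohol (O–C3–C4–C5=C6). Its seco form has a C6–H that is allylic to an isopropenyl group and γ to an enone, and C1–C6 sit in a 1,5-dien-3-ol array, so two pericyclic events stand in for a cation–olefin cyclisation that could not carry the C3 oxygen.
4. Stereochemistry: C3 is set once by a chiral phosphoric acid, handed to C6 in the chair oxy-Cope transition state and handed back from C6 to C3 in the ene closure; C6′ is bought with (R)-α-ionone and C3′ comes from a CBS reduction; E geometry comes from the Negishi, Heck and Wittig steps and thermal equilibration.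

Key step: step 5

Remark: (R)-(+)-α-ionone of high enantiomeric purity is taken as a purchasable starting material; carotenoid numbering is used for atoms (C1–C6 β ring, primed numbers for the ε half).

**Step 1**
Reactants: 1 3-methylbut-2-enal (prenal); 2 allenylboronic acid pinacol ester
Product: 3 (4R)-6-methylhept-5-en-1-yn-4-ol
Conditions: (R)-TRIP (10 mol %), 4 Å MS, toluene, −20 °C; aq. NaHCO3 work-up
Reagents that add atoms: none
Why: Chiral Brønsted acid-catalysed propargylboration: the allenylboronate adds through its γ-carbon in a closed six-membered transition state organised by the phosphoric acid, whose chirality should set C3 as R (the antipodal acid would be taken if the sense proved opposite), and the conjugated aldehyde reacts only at the carbonyl group.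

**Step 2**
Reactants: 3 (4R)-6-methylhept-5-en-1-yn-4-ol
Product: 5 (1E,4R)-1-iodo-2,6-dimethylhepta-1,5-dien-4-ol, via alkenylalane 4 (not isolated)
Conditions: Me3Al (3 equiv), Cp2ZrCl2 (0.3 equiv), H2O (1 equiv), CH2Cl2, −20 °C; then I2, THF, −30 °C; aq. NaHCO3, potassium sodium tartrate (KNaC4H4O6)
Reagents that add atoms: trimethylaluminium C[Al](C)C; iodine II
Why: Negishi carboalumination: zirconium-catalysed syn addition of Me–Al to the terminal alkyne (methyl to the internal carbon, assisted by the aluminium alkoxide) followed by iodinolysis with retention should give the (E)-iodide that carries C5, its methyl group and C6, and the carbinol centre is not touched.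

**Step 3**
Reactants: 5 (1E,4R)-1-iodo-2,6-dimethylhepta-1,5-dien-4-ol; 6 2-methyl-2-vinyl-1,3-dioxolane
Product: 7 (4R,6E,8E)-2,6-dimethyl-9-(2-methyl-1,3-dioxolan-2-yl)nona-2,6,8-trien-4-ol
Conditions: Pd(OAc)2 (5 mol %), K2CO3, Bu4NCl, DMF, 50 °C
Reagents that add atoms: none
Why: Mizoroki–Heck reaction: the alkenylpalladium species adds to the unhindered terminus of the monosubstituted alkene and syn β-hydride elimination, possible in one direction only because the ketal carbon bears no hydrogen, should give the (6E,8E)-diene with the ketone masked for the next step.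

**Step 4**
Reactants: 7 (4R,6E,8E)-2,6-dimethyl-9-(2-methyl-1,3-dioxolan-2-yl)nona-2,6,8-trien-4-ol
Product: 10 (4R,5E)-3,3-dimethyl-7-oxo-4-(prop-1-en-2-yl)oct-5-enal, via potassium enolate 8 (not isolated), via aldehyde ketal 9 (not isolated)
Conditions: KH (2 equiv), 18-crown-6 (2 equiv), THF, 0 → 40 °C; AcOH, −78 °C; then PPTS (cat.), acetone–H2O, 20 °C
Reagents that add atoms: water O
Why: Anionic oxy-Cope rearrangement: the potassium alkoxide of the 1,5-dien-3-ol should rearrange through a chair transition state in which the oxido group is equatorial (an axial one would be 1,3-diaxial to the Z-methyl group on C1) and the E-configured C5=C6 bond holds the side chain equatorial, so that the C3 chirality is relayed to C6 (R) as the C1–C6 bond with its quaternary centre forms and C3–C4 breaks, after which protonation and mild acid give the aldehyde and unmask the enone.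

**Step 5**
Reactants: 10 (4R,5E)-3,3-dimethyl-7-oxo-4-(prop-1-en-2-yl)oct-5-enal
Product: 11 (3R)-3-hydroxy-β-ionone [(E)-4-[(4R)-4-hydroxy-2,6,6-trimethylcyclohex-1-en-1-yl]but-3-en-2-one]
Conditions: Me2AlCl (2.2 equiv, 1 M in hexanes), CH2Cl2, −78 → −40 °C; 1 M HCl, 0 °C
Reagents that add atoms: none
Why: Proposed new method: Me2AlCl activates the aldehyde, the terminal CH2 of the isopropenyl group (C4) bonds to the carbonyl carbon (C3) and, in the same bicyclo[2.2.2]octane-like array, the doubly activated C6–H (allylic and γ to the enone) is delivered to oxygen, so that the ring, the carbinol and the tetrasubstituted C5=C6 bond conjugated to the enone should arise together. The closest known reaction is the Me2AlCl-promoted type-2 carbonyl-ene cyclisation of 5-methylhex-5-enals to 3-methylenecyclohexanols; what is new is hydrogen transfer from the tether carbon (type-3 topology) instead of from the methyl group. The six-membered ring closes in a 6-exo-trig mode at the aldehyde carbon (carbonyl oxygen exocyclic) with all three ene carbons endocyclic. The new stereocentre C3 is controlled by the sacrificial C6 centre: suprafacial transfer of H6 to the carbonyl oxygen forces the oxygen to lie cis to H6, that is trans to the side chain, which translates (6R) into (3R), and the stepwise alternative (chair cation with equatorial oxygen and equatorial side chain, axial H6 lost) leads to the same sense. The step needs loss of H6 in preference to a C18 methyl hydrogen and no epimerisation of C6 before C–C bond formation: H6 is the weakest and most acidic C–H and its loss gives the conjugated dienone, the competing type-2 transition state would place the complexed oxygen syn-axial to a C1 methyl group, the low temperature and non-basic medium protect C6, and the electron-poor enone alkene cannot compete as a nucleophile.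

**Step 6**
Reactants: 11 (3R)-3-hydroxy-β-ionone; 12 vinylmagnesium bromide
Product: 13 (3R)-3-hydroxy-9-vinyl-β-ionol [(1R)-4-[(1E)-3-hydroxy-3-methylpenta-1,4-dien-1-yl]-3,5,5-trimethylcyclohex-3-en-1-ol, both C9 epimers]
Conditions: CH2=CHMgBr (3 equiv), THF, −20 → 0 °C; aq. NH4Cl
Reagents that add atoms: none
Why: Grignard 1,2-addition to the dienone carbonyl, as for β-ionone itself, after the first equivalent has deprotonated the hydroxyl group; the new C9 centre is formed without control and is removed in step 7.

**Step 7**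
Reactants: 13 (3R)-3-hydroxy-9-vinyl-β-ionol
Product: 14 [(2E,4E)-5-[(4R)-4-hydroxy-2,6,6-trimethylcyclohex-1-en-1-yl]-3-methylpenta-2,4-dien-1-yl]triphenylphosphonium bromide
Conditions: Ph3P·HBr (1.05 equiv), MeOH, 0 → 20 °C; (9E) salt crystallised
Reagents that add atoms: triphenylphosphine hydrobromide [Br-].[PH+](c1ccccc1)(c1ccccc1)c1ccccc1
Why: Acid-mediated allylic transposition to the Wittig salt: HBr ionises the tertiary bis-allylic alcohol and Ph3P captures the pentadienyl cation at its primary terminus (SN1′), while the non-allylic C3 hydroxyl group is not ionised.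

**Step 8**
Reactants: 14 β C15 phosphonium bromide; 15 (2E,4E,6E)-2,7-dimethylocta-2,4,6-trienedial
Product: 17 (3R)-3-hydroxy-12′-apo-β-caroten-12′-al, via phosphorus ylide 16 (not isolated)
Conditions: 15 (3 equiv), NaOMe (1.1 equiv), MeOH–CH2Cl2, −10 → 20 °C; then heptane–EtOH, reflux (Z → E), dark
Reagents that add atoms: none
Why: Wittig olefination: the semi-stabilised ylide condenses with one formyl group of the symmetrical dialdehyde (used in excess to suppress double condensation) to form C11=C12, and the Z/E mixture is equilibrated thermally to the all-E polyene aldehyde.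

**Step 9**
Reactants: 17 (3R)-3-hydroxy-12′-apo-β-caroten-12′-al
Product: 18 (3R)-12′-apo-β-carotene-3,12′-diol
Conditions: NaBH4, MeOH–THF, 0 °C
Reagents that add atoms: none
Why: Hydride 1,2-reduction of the polyenal with NaBH4, which leaves the polyene and the secondary alcohol untouched.

**Step 10**
Reactants: 18 (3R)-12′-apo-β-carotene-3,12′-diol
Product: 19 [(3R)-3-hydroxy-12′-apo-β-caroten-12′-yl]triphenylphosphonium bromide
Conditions: Ph3P·HBr (1.05 equiv), MeOH–CH2Cl2, 0 → 20 °C, dark
Reagents that add atoms: triphenylphosphine hydrobromide [Br-].[PH+](c1ccccc1)(c1ccccc1)c1ccccc1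
Why: Same allylic phosphonium salt formation as in step 7 (as for retinol): ionisation of the primary polyenylic alcohol and capture by Ph3P at the terminal carbon, which keeps the conjugation, while the C3 alcohol again stays.

**Step 11**
Reactants: 20 (R)-α-ionone; 21 diethyl (cyanomethyl)phosphonate
Product: 23 (2E,4E)-3-methyl-5-[(1R)-2,6,6-trimethylcyclohex-2-en-1-yl]penta-2,4-dienenitrile, via phosphonate carbanion 22 (not isolated)
Conditions: NaH (1.0 equiv), THF, 0 °C (anion preformed), then 20, 0 → 20 °C; (9Z) isomer removed by chromatography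
Reagents that add atoms: none
Why: Horner–Wadsworth–Emmons olefination of the methyl ketone gives mainly the (9E)-nitrile and adds C10 and C11, and the preformed, weakly basic carbanion should leave the C6′ stereocentre intact.

**Step 12**
Reactants: 23 (9E)-α-ionylideneacetonitrile
Product: 24 (2E,4E)-3-methyl-5-[(1R)-2,6,6-trimethyl-4-oxocyclohex-2-en-1-yl]penta-2,4-dienenitrile
Conditions: CrO3 (0.1 equiv), t-BuOOH (70 % aq., 5 equiv), CH2Cl2, 20 °C
Reagents that add atoms: tert-butyl hydroperoxide CC(C)(C)OO
Why: Allylic C–H oxidation (chromium-catalysed peroxide oxidation, as known for α-ionone itself): the ring methylene C3′, the only allylic CH2, is converted into the enone carbonyl, while the hindered tertiary C6′–H is left.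

**Step 13**
Reactants: 24 3′-oxo nitrile
Product: 25 (2E,4E)-5-[(1R,4R)-4-hydroxy-2,6,6-trimethylcyclohex-2-en-1-yl]-3-methylpenta-2,4-dienenitrile
Conditions: (S)-2-methyl-CBS-oxazaborolidine (0.2 equiv), catecholborane (1.5 equiv), toluene, −78 °C; MeOH, aq. NaHCO3; minor 3′-epimer removed by chromatography
Reagents that add atoms: none
Why: Corey–Bakshi–Shibata reduction: with the ring alkene as the larger carbonyl substituent the (S)-catalyst should deliver hydride to the face that gives (3′R), that is trans to the C6′ side chain, under reagent control, and only the ketone reacts (1,2).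

**Step 14**
Reactants: 25 (3′R,6′R)-hydroxy nitrile
Product: 27 (2E,4E)-5-[(1R,4R)-4-hydroxy-2,6,6-trimethylcyclohex-2-en-1-yl]-3-methylpenta-2,4-dienal, via aluminium imide 26 (not isolated)
Conditions: i-Bu2AlH (2.5 equiv), CH2Cl2, −78 °C; then wet SiO2, aq. potassium sodium tartrate (KNaC4H4O6), 0 °C
Reagents that add atoms: water O
Why: Partial reduction of the nitrile by i-Bu2AlH stops at the aluminium imide, whose mild hydrolysis gives the (E,E)-dienal without acid that could ionise the allylic C3′ alcohol.

**Step 15**
Reactants: 19 β C25 phosphonium bromide; 27 ε C15 hydroxy aldehyde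
Product: 29 (3R,3′R,6′R)-β,ε-carotene-3,3′-diol (lutein), via phosphorus ylide 28 (not isolated)
Conditions: 1,2-epoxybutane (excess), EtOH, reflux, dark, argon
Reagents that add atoms: none
Why: Wittig olefination forms C11′=C12′ and completes the C40 skeleton; the epoxide serves as a neutral HBr scavenger so that the base-sensitive C6′–H is not endangered, the free hydroxyl groups are tolerated and heating equilibrates to the all-E isomer.

**Step 16**
Reactants: 29 lutein; 30 tetradecanoyl chloride (myristoyl chloride)
Product: 31 lutein dimyristate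
Conditions: 30 (2.5 equiv), pyridine, DMAP (cat.), CH2Cl2, 0 → 20 °C, dark
Reagents that add atoms: none
Why: DMAP-catalysed acylation of both secondary alcohols (one homoallylic, one allylic) by the acid chloride proceeds at oxygen with retention at C3 and C3′ under non-acidic conditions.

**Compound list**

1 | 3-methylbut-2-enal (prenal) | CC(C)=CC=O | starting material
2 | allenylboronic acid pinacol ester | C=C=CB1OC(C)(C)C(C)(C)O1 | starting material
3 | (4R)-6-methylhept-5-en-1-yn-4-ol | CC(C)=C[C@H](O)CC#C | intermediate
4 | (E)-alkenyl(dimethyl)alane, O-dimethylaluminium alkoxide, from 3 | CC(C)=C[C@H](O[Al](C)C)C/C(C)=C/[Al](C)C | intermediate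
5 | (1E,4R)-1-iodo-2,6-dimethylhepta-1,5-dien-4-ol | CC(C)=C[C@H](O)C/C(C)=C/I | intermediate
6 | 2-methyl-2-vinyl-1,3-dioxolane | C=CC1(C)OCCO1 | starting material
7 | (4R,6E,8E)-2,6-dimethyl-9-(2-methyl-1,3-dioxolan-2-yl)nona-2,6,8-trien-4-ol | CC(C)=C[C@H](O)C/C(C)=C/C=C/C1(C)OCCO1 | intermediate
8 | potassium (E)-enolate of aldehyde 9 | [K+].[O-]/C=C/C(C)(C)[C@@H](C(C)=C)/C=C/C1(C)OCCO1 | intermediate
9 | (4R,5E)-3,3-dimethyl-6-(2-methyl-1,3-dioxolan-2-yl)-4-(prop-1-en-2-yl)hex-5-enal | O=CCC(C)(C)[C@@H](C(C)=C)/C=C/C1(C)OCCO1 | intermediate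
10 | (4R,5E)-3,3-dimethyl-7-oxo-4-(prop-1-en-2-yl)oct-5-enal | O=CCC(C)(C)[C@@H](C(C)=C)/C=C/C(C)=O | intermediate
11 | (3R)-3-hydroxy-β-ionone | O[C@@H]1CC(C)=C(/C=C/C(C)=O)C(C)(C)C1 | intermediate
12 | vinylmagnesium bromide | C=C[Mg]Br | starting material
13 | (3R)-3-hydroxy-9-vinyl-β-ionol (both C9 epimers) | O[C@@H]1CC(C)=C(/C=C/C(C)(O)C=C)C(C)(C)C1 | intermediate
14 | [(2E,4E)-5-[(4R)-4-hydroxy-2,6,6-trimethylcyclohex-1-en-1-yl]-3-methylpenta-2,4-dien-1-yl]triphenylphosphonium bromide | [Br-].O[C@@H]1CC(C)=C(/C=C/C(C)=C/C[P+](c2ccccc2)(c2ccccc2)c2ccccc2)C(C)(C)C1 | intermediate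
15 | (2E,4E,6E)-2,7-dimethylocta-2,4,6-trienedial | O=C/C(C)=C/C=C/C=C(C)/C=O | starting material
16 | phosphorus ylide of 14 | O[C@@H]1CC(C)=C(/C=C/C(C)=C/C=P(c2ccccc2)(c2ccccc2)c2ccccc2)C(C)(C)C1 | intermediate
17 | (3R)-3-hydroxy-12′-apo-β-caroten-12′-al | O[C@@H]1CC(C)=C(/C=C/C(C)=C/C=C/C(C)=C/C=C/C=C(C)/C=O)C(C)(C)C1 | intermediate
18 | (3R)-12′-apo-β-carotene-3,12′-diol | O[C@@H]1CC(C)=C(/C=C/C(C)=C/C=C/C(C)=C/C=C/C=C(C)/CO)C(C)(C)C1 | intermediate
19 | [(3R)-3-hydroxy-12′-apo-β-caroten-12′-yl]triphenylphosphonium bromide | [Br-].O[C@@H]1CC(C)=C(/C=C/C(C)=C/C=C/C(C)=C/C=C/C=C(C)/C[P+](c2ccccc2)(c2ccccc2)c2ccccc2)C(C)(C)C1 | intermediate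
20 | (R)-α-ionone | CC(=O)/C=C/[C@H]1C(C)=CCCC1(C)C | starting material
21 | diethyl (cyanomethyl)phosphonate | CCOP(=O)(CC#N)OCC | starting material
22 | sodium salt of the carbanion of 21 | [Na+].CCOP(=O)([CH-]C#N)OCC | intermediate
23 | (2E,4E)-3-methyl-5-[(1R)-2,6,6-trimethylcyclohex-2-en-1-yl]penta-2,4-dienenitrile | N#C/C=C(C)/C=C/[C@H]1C(C)=CCCC1(C)C | intermediate
24 | (2E,4E)-3-methyl-5-[(1R)-2,6,6-trimethyl-4-oxocyclohex-2-en-1-yl]penta-2,4-dienenitrile | N#C/C=C(C)/C=C/[C@H]1C(C)=CC(=O)CC1(C)C | intermediate
25 | (2E,4E)-5-[(1R,4R)-4-hydroxy-2,6,6-trimethylcyclohex-2-en-1-yl]-3-methylpenta-2,4-dienenitrile | N#C/C=C(C)/C=C/[C@H]1C(C)=C[C@H](O)CC1(C)C | intermediate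
26 | N-(diisobutylaluminio) imine of 27, O-diisobutylaluminium alkoxide | CC(C)C[Al](CC(C)C)N=C/C=C(C)/C=C/[C@H]1C(C)=C[C@H](O[Al](CC(C)C)CC(C)C)CC1(C)C | intermediate
27 | (2E,4E)-5-[(1R,4R)-4-hydroxy-2,6,6-trimethylcyclohex-2-en-1-yl]-3-methylpenta-2,4-dienal | O=C/C=C(C)/C=C/[C@H]1C(C)=C[C@H](O)CC1(C)C | intermediate
28 | phosphorus ylide of 19 | O[C@@H]1CC(C)=C(/C=C/C(C)=C/C=C/C(C)=C/C=C/C=C(C)/C=P(c2ccccc2)(c2ccccc2)c2ccccc2)C(C)(C)C1 | intermediate
29 | (3R,3′R,6′R)-β,ε-carotene-3,3′-diol (lutein) | O[C@@H]1CC(C)=C(/C=C/C(C)=C/C=C/C(C)=C/C=C/C=C(C)/C=C/C=C(C)/C=C/[C@H]2C(C)=C[C@H](O)CC2(C)C)C(C)(C)C1 | intermediate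
30 | tetradecanoyl chloride (myristoyl chloride) | CCCCCCCCCCCCCC(=O)Cl | starting material
31 | lutein dimyristate | CCCCCCCCCCCCCC(=O)O[C@@H]1CC(C)=C(/C=C/C(C)=C/C=C/C(C)=C/C=C/C=C(C)/C=C/C=C(C)/C=C/[C@H]2C(C)=C[C@H](OC(=O)CCCCCCCCCCCCC)CC2(C)C)C(C)(C)C1 | target

**Step count and risks**

Total steps: 16. Longest linear sequence: 12 steps (steps 1–10, then 15 and 16).

Step 5 (proposed new method). The risk is that hydrogen is transferred from the C18 methyl group instead of from C6, which gives the exocyclic alkene, or that a stepwise cationic path loosens the transfer of chirality from C6 to C3. The fallback uses the established reaction of this substrate class and starts from 10. 10 is cyclised with the bulky MeAl(OAr)2 (Ar = 4-bromo-2,6-di-tert-butylphenyl) in CH2Cl2 at −78 °C in the known type-2 carbonyl-ene mode to (E)-4-[(1S,4S)-4-hydroxy-2,2-dimethyl-6-methylidenecyclohexyl]but-3-en-2-one F1, the 3,6-trans exocyclic-methylene alcohol. F1 still carries C6 and is separated from its C3 epimer by chromatography. DBU in toluene (or NaOMe in MeOH) then moves the double bond into conjugation, as in the known isomerisation of α- and γ-ionone to β-ionone, and returns the route at 11. Should the 3,6-cis relationship prevail in this mode, the antipodal phosphoric acid is used in step 1 so that the cis isomer then carries (3R).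

Step 4. The risk is heterolytic fragmentation of the alkoxide (retro-allylation to prenal and a pentadienyl anion), a competing 1,3-shift, or partial passage through a boat transition state that lowers the chirality transfer. The fallback avoids the free alkoxide and starts from 7. 7 is silylated (Me3SiCl, imidazole, CH2Cl2) to the trimethylsilyl ether of 7 F2, which is rearranged thermally (siloxy-Cope, decalin, 180–200 °C, base-washed sealed tube) to the trimethylsilyl enol ether of 9 F3. PPTS in acetone–water cleaves the silyl enol ether and the ketal together and returns the route at 10.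

Step 13. The risk is poor facial selectivity when catalyst control and the intrinsic bias of the ring (gem-dimethyl group and C6′ side chain) oppose each other. The fallback uses substrate control followed by inversion and starts from 24. 24 is reduced with NaBH4/CeCl3·7H2O in MeOH at −40 °C (Luche reduction), and the 3′,6′-cis alcohol (2E,4E)-5-[(1R,4S)-4-hydroxy-2,6,6-trimethylcyclohex-2-en-1-yl]-3-methylpenta-2,4-dienenitrile F4 is isolated. Mitsunobu reaction (4-nitrobenzoic acid, Ph3P, diisopropyl azodicarboxylate, THF, 0 °C) inverts C3′ to the (1R,4R)-4-nitrobenzoate F5. Methanolysis (K2CO3, MeOH, 0 °C) returns the route at 25; any 25 formed directly in the reduction is combined with it.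

**Further compounds**

F1 | step 5 | (E)-4-[(1S,4S)-4-hydroxy-2,2-dimethyl-6-methylidenecyclohexyl]but-3-en-2-one (3,6-trans-3-hydroxy-γ-ionone) | CC(=O)/C=C/[C@@H]1C(=C)C[C@@H](O)CC1(C)C
F2 | step 4 | trimethylsilyl ether of 7 | CC(C)=C[C@H](O[Si](C)(C)C)C/C(C)=C/C=C/C1(C)OCCO1
F3 | step 4 | trimethylsilyl enol ether of 9 | C[Si](C)(C)O/C=C/C(C)(C)[C@@H](C(C)=C)/C=C/C1(C)OCCO1
F4 | step 13 | (2E,4E)-5-[(1R,4S)-4-hydroxy-2,6,6-trimethylcyclohex-2-en-1-yl]-3-methylpenta-2,4-dienenitrile | N#C/C=C(C)/C=C/[C@H]1C(C)=C[C@@H](O)CC1(C)C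
F5 | step 13 | (1R,4R)-4-[(1E,3E)-4-cyano-3-methylbuta-1,3-dien-1-yl]-3,5,5-trimethylcyclohex-2-en-1-yl 4-nitrobenzoate | N#C/C=C(C)/C=C/[C@H]1C(C)=C[C@H](OC(=O)c2ccc(cc2)[N+](=O)[O-])CC1(C)C
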